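Ring A carries O1 (on C8a) para to the free hydroxyl on C6, so it is a masked 1,4-benzoquinone whose C8a oxygen can be delivered to C2. The pyran ring is therefore disconnected at O1–C2: a 5-(2-arylallyl)-2,3-dimethoxy-1,4-benzoquinone is tautomerised by base through its acidic C4 methylene to a vinyl ortho-quinone methide, and oxa-6π electrocyclisation joins the quinone oxygen to the terminal methylene, closing the ring and releasing the C6 phenol in one redox-neutral operation. Both arenes derive from 2,3-dimethoxyphenol, the C2–C3–C4 unit from 2,3-dibromopropene; C3 is then set by iridium-catalysed asymmetric hydrogenation of the resulting isoflav-3-ene.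

Key step: step 6

Remark: isoflavan numbering is used (O1, C2, C3, C4, C4a, C5 to C8, C8a; ring B atoms primed); C3 of the target is S (C2 > C1' > C4 > H). It is assumed that the antipode of the P,N ligand in step 7 can be chosen so that hydrogen reaches the face of C3 that gives 3S.

Step 1
Reactants: 1 2,3-dimethoxyphenol
Product: 2 1,2-dimethoxy-3-(methoxymethoxy)benzene
Conditions: MOMCl, iPr2NEt, CH2Cl2, 0 °C to rt
Reagents that add atoms: chloromethyl methyl ether (MOMCl), COCCl
Why: O-alkylation of the phenol (Williamson-type) should install a MOM ether that later directs the ortho-lithiation and masks the 2'-oxygen of ring B through the oxidation and the key step.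

Step 2
Reactants: 1 2,3-dimethoxyphenol; 3 2,3-dibromopropene
Product: 4 1-[(2-bromoprop-2-en-1-yl)oxy]-2,3-dimethoxybenzene
Conditions: K2CO3, acetone, reflux
Reagents that add atoms: none
Why: Williamson ether synthesis, in which the phenoxide should displace only the allylic bromide because the vinylic bromide is inert to SN2.

Step 3
Reactants: 2 1,2-dimethoxy-3-(methoxymethoxy)benzene; 4 1-[(2-bromoprop-2-en-1-yl)oxy]-2,3-dimethoxybenzene
Product: 7 1-({2-[3,4-dimethoxy-2-(methoxymethoxy)phenyl]prop-2-en-1-yl}oxy)-2,3-dimethoxybenzene, via aryllithium 5 (not isolated), via arylzinc chloride 6 (not isolated)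
Conditions: n-BuLi, THF, 0 °C; ZnCl2, 0 °C to rt; then 4, Pd(OAc)2 (2 mol %), SPhos (4 mol %), THF, 40 °C
Reagents that add atoms: none
Why: Directed ortho-metalation next to the OMOM group (a stronger director than OMe), transmetalation to zinc and Negishi coupling at the vinylic C–Br bond, which zerovalent palladium should enter much faster than it ionises the allyl aryl ether.

Step 4
Reactants: 7 1-({2-[3,4-dimethoxy-2-(methoxymethoxy)phenyl]prop-2-en-1-yl}oxy)-2,3-dimethoxybenzene
Product: 9 6-{2-[3,4-dimethoxy-2-(methoxymethoxy)phenyl]prop-2-en-1-yl}-2,3-dimethoxyphenol, via cyclohexadienone 8 (not isolated)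
Conditions: PhNEt2, 190 °C, argon
Reagents that add atoms: none
Why: Aromatic Claisen rearrangement ([3,3]-sigmatropic shift) to the only free ortho position followed by enolisation, in which the former O-bound CH2 becomes the terminal =CH2 (future C2) and the basic solvent should suppress acid-catalysed cyclisation of the product.

Step 5
Reactants: 9 6-{2-[3,4-dimethoxy-2-(methoxymethoxy)phenyl]prop-2-en-1-yl}-2,3-dimethoxyphenol
Product: 10 5-{2-[3,4-dimethoxy-2-(methoxymethoxy)phenyl]prop-2-en-1-yl}-2,3-dimethoxycyclohexa-2,5-diene-1,4-dione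
Conditions: (KSO3)2NO, KH2PO4, H2O/acetone, 0 °C to rt
Reagents that add atoms: potassium nitrosodisulfonate, [K+].[K+].[O]N(S(=O)(=O)[O-])S(=O)(=O)[O-]
Why: Teuber oxidation of a phenol with a free para position to the para-quinone, which should leave the alkene and the fully etherified ring B untouched and supplies the oxygen that becomes the C6 hydroxyl.

Step 6
Reactants: 10 5-{2-[3,4-dimethoxy-2-(methoxymethoxy)phenyl]prop-2-en-1-yl}-2,3-dimethoxycyclohexa-2,5-diene-1,4-dione
Product: 12 3-[3,4-dimethoxy-2-(methoxymethoxy)phenyl]-7,8-dimethoxy-2H-chromen-6-ol, via vinyl ortho-quinone methide 11 (not isolated)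
Conditions: Et3N (0.5 equiv), degassed toluene (0.02 M), rt to 60 °C, argon
Reagents that add atoms: none
Why: Et3N removes one of the C4 protons, which are acidified twice over (vinylogous α-position of the C6 carbonyl through C4a=C5, and allylic to C3=C2), and O-protonation of the dienolate at the C6 oxygen gives the hydroxy vinyl ortho-quinone methide 11, whose O=C8a–C4a=C4–C3=C2 unit is a 1-oxatriene. Thermal disrotatory oxa-6π electrocyclisation then bonds the C8a oxygen (O1) to the terminal methylene C2, which closes the pyran ring, makes ring A aromatic and leaves the former C6 carbonyl as the free phenol. The closest known reaction type is the base-induced isomerisation of allyl- and prenylquinones to 2H-chromen-6-ols (ubiquinone to ubichromenol), familiar from biomimetic chromene synthesis. The single ring closes in the 6π-electrocyclic mode, and no stereocentre arises because C3 remains trigonal until step 7. The step needs enolisation towards C4 only, the Z methide geometry (C3 syn to the C8a carbonyl) and closure faster than intermolecular trapping of the methide: C4 carries the only acidic C–H bonds, the E and Z methides interconvert through the reversible tautomerisation, dilution favours the unimolecular pericyclic step, and the MOM ether on the 2'-oxygen of ring B removes the only internal nucleophile that could add to C4.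

Step 7
Reactants: 12 3-[3,4-dimethoxy-2-(methoxymethoxy)phenyl]-7,8-dimethoxy-2H-chromen-6-ol
Product: 13 (3S)-3-[3,4-dimethoxy-2-(methoxymethoxy)phenyl]-7,8-dimethoxy-3,4-dihydro-2H-chromen-6-ol
Conditions: H2 (50 bar), [Ir(cod)(ThrePHOX)][B(3,5-(CF3)2C6H3)4] (2 mol %), CH2Cl2, rt
Reagents that add atoms: none
Why: Iridium-catalysed asymmetric hydrogenation of a trisubstituted cyclic aryl alkene with a cationic P,N-ligated catalyst of the class used for 3-aryl-2H-chromenes, in which the chiral ligand pocket should differentiate the faces of C3=C4 so that hydrogen adds to C3 from the face giving the S centre (catalyst control).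

Step 8
Reactants: 13 (3S)-3-[3,4-dimethoxy-2-(methoxymethoxy)phenyl]-7,8-dimethoxy-3,4-dihydro-2H-chromen-6-ol
Product: 14 (3S)-3-(2-hydroxy-3,4-dimethoxyphenyl)-7,8-dimethoxy-3,4-dihydro-2H-chromen-6-ol
Conditions: HCl (1 M in MeOH), 40 °C
Reagents that add atoms: none
Why: Acid-catalysed acetal exchange should remove the MOM group only after the alkene is saturated (so the 2'-phenol cannot add to C4), and C3 has neither an acidic hydrogen nor an ionisable bond, so its configuration should be retained.

Compound list
1 | 2,3-dimethoxyphenol | COc1cccc(O)c1OC | starting material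
2 | 1,2-dimethoxy-3-(methoxymethoxy)benzene | COCOc1cccc(OC)c1OC | intermediate
3 | 2,3-dibromopropene | C=C(Br)CBr | starting material
4 | 1-[(2-bromoprop-2-en-1-yl)oxy]-2,3-dimethoxybenzene | C=C(Br)COc1cccc(OC)c1OC | intermediate
5 | [3,4-dimethoxy-2-(methoxymethoxy)phenyl]lithium | [Li]c1ccc(OC)c(OC)c1OCOC | intermediate (not isolated)
6 | [3,4-dimethoxy-2-(methoxymethoxy)phenyl]zinc chloride | Cl[Zn]c1ccc(OC)c(OC)c1OCOC | intermediate (not isolated)
7 | 1-({2-[3,4-dimethoxy-2-(methoxymethoxy)phenyl]prop-2-en-1-yl}oxy)-2,3-dimethoxybenzene | C=C(COc1cccc(OC)c1OC)c1ccc(OC)c(OC)c1OCOC | intermediate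
8 | 6-{2-[3,4-dimethoxy-2-(methoxymethoxy)phenyl]prop-2-en-1-yl}-2,3-dimethoxycyclohexa-2,4-dien-1-one (transient, racemic at C6) | C=C(CC1C=CC(OC)=C(OC)C1=O)c1ccc(OC)c(OC)c1OCOC | intermediate (not isolated)
9 | 6-{2-[3,4-dimethoxy-2-(methoxymethoxy)phenyl]prop-2-en-1-yl}-2,3-dimethoxyphenol | C=C(Cc1ccc(OC)c(OC)c1O)c1ccc(OC)c(OC)c1OCOC | intermediate
10 | 5-{2-[3,4-dimethoxy-2-(methoxymethoxy)phenyl]prop-2-en-1-yl}-2,3-dimethoxycyclohexa-2,5-diene-1,4-dione | C=C(CC1=CC(=O)C(OC)=C(OC)C1=O)c1ccc(OC)c(OC)c1OCOC | intermediate
11 | (6Z)-6-{2-[3,4-dimethoxy-2-(methoxymethoxy)phenyl]prop-2-en-1-ylidene}-4-hydroxy-2,3-dimethoxycyclohexa-2,4-dien-1-one | C=C(/C=C1/C=C(O)C(OC)=C(OC)C1=O)c1ccc(OC)c(OC)c1OCOC | intermediate (not isolated)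
12 | 3-[3,4-dimethoxy-2-(methoxymethoxy)phenyl]-7,8-dimethoxy-2H-chromen-6-ol | COCOc1c(C2=Cc3cc(O)c(OC)c(OC)c3OC2)ccc(OC)c1OC | intermediate
13 | (3S)-3-[3,4-dimethoxy-2-(methoxymethoxy)phenyl]-7,8-dimethoxy-3,4-dihydro-2H-chromen-6-ol | COc1ccc([C@H]2COc3c(cc(O)c(OC)c3OC)C2)c(OCOC)c1OC | intermediate
14 | (3S)-3-(2-hydroxy-3,4-dimethoxyphenyl)-7,8-dimethoxy-3,4-dihydro-2H-chromen-6-ol | COc1ccc([C@H]2COc3c(cc(O)c(OC)c3OC)C2)c(O)c1OC | target

Total step count: 8. Longest linear sequence: 7 steps (step 1 or step 2, then steps 3 to 8).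

Steps most likely to fail

Step 6. The ortho-quinone methide may be consumed by hetero-Diels–Alder dimerisation or conjugate addition before it cyclises, or the dienolate may be reprotonated at C2 and stall as the conjugated styrylquinone. The fallback sets out from 10 and comes back at 13.
- The quinone is reduced with Na2S2O4 (EtOAc/H2O) to the 2-arylallyl hydroquinone F1.
- Hydroboration of the 1,1-disubstituted alkene with excess 9-BBN (THF; two equivalents are taken up by the phenols) and oxidation with NaBO3·4H2O should give the racemic anti-Markovnikov primary alcohol F2.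
- Mitsunobu etherification (PPh3, DIAD, THF, 0 °C, high dilution) should close the same O1–C2 bond by SN2 (6-exo-tet; only the phenol ortho to the side chain can reach) to give the racemic MOM-protected isoflavan F3.
- The enantiomers of F3 are separated by preparative chromatography on a chiral stationary phase; the 3S enantiomer is 13, which continues with step 8.

Step 7. Facial discrimination may be poor because the ortho-substituted ring B is twisted out of the alkene plane, and the free C6 phenol may inhibit the cationic catalyst. The fallback sets out from 12 and comes back at 13.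
- The C6 hydroxyl is acylated with (1S,4R)-camphanic chloride (Et3N, DMAP, CH2Cl2) to give the chromenyl camphanate F4.
- Hydrogenation (H2, palladium on carbon, EtOAc) should give the two C3-epimeric camphanates, the 3S ester F5 and the 3R ester F6.
- The epimers are separated by fractional crystallisation or chromatography, and methanolysis of F5 (K2CO3, MeOH, rt) should return 13.

Step 3. Zerovalent palladium may ionise the allyl aryl ether of 4 or 7 with loss of the phenoxide, and lithiation may be incompletely regioselective. The fallback sets out from 1 and 5 and comes back at 7.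
- Phenol 1 is alkylated with 2-chloro-N-methoxy-N-methylacetamide (K2CO3, DMF) to give the aryloxy Weinreb amide F7.
- Addition of aryllithium 5 (THF, −78 °C) should stop at the chelated tetrahedral adduct and give, on work-up, the aryl aryloxymethyl ketone F8.
- Wittig methylenation (Ph3PCH3Br, KOtBu, THF) should then give 7 without any palladium.

Further compounds
F1 | step 6 | 2-{2-[3,4-dimethoxy-2-(methoxymethoxy)phenyl]prop-2-en-1-yl}-5,6-dimethoxybenzene-1,4-diol | C=C(Cc1cc(O)c(OC)c(OC)c1O)c1ccc(OC)c(OC)c1OCOC
F2 | step 6 | racemic 2-{2-[3,4-dimethoxy-2-(methoxymethoxy)phenyl]-3-hydroxypropyl}-5,6-dimethoxybenzene-1,4-diol | OCC(Cc1cc(O)c(OC)c(OC)c1O)c1ccc(OC)c(OC)c1OCOC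
F3 | step 6 | racemic 3-[3,4-dimethoxy-2-(methoxymethoxy)phenyl]-7,8-dimethoxy-3,4-dihydro-2H-chromen-6-ol | COc1ccc(C2COc3c(cc(O)c(OC)c3OC)C2)c(OCOC)c1OC
F4 | step 7 | 3-[3,4-dimethoxy-2-(methoxymethoxy)phenyl]-7,8-dimethoxy-2H-chromen-6-yl (1S,4R)-camphanate | C[C@]12CC[C@](C(=O)Oc3cc4C=C(c5ccc(OC)c(OC)c5OCOC)COc4c(OC)c3OC)(OC1=O)C2(C)C
F5 | step 7 | (3S)-3-[3,4-dimethoxy-2-(methoxymethoxy)phenyl]-7,8-dimethoxy-3,4-dihydro-2H-chromen-6-yl (1S,4R)-camphanate | C[C@]12CC[C@](C(=O)Oc3cc4C[C@@H](c5ccc(OC)c(OC)c5OCOC)COc4c(OC)c3OC)(OC1=O)C2(C)C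
F6 | step 7 | (3R)-3-[3,4-dimethoxy-2-(methoxymethoxy)phenyl]-7,8-dimethoxy-3,4-dihydro-2H-chromen-6-yl (1S,4R)-camphanate | C[C@]12CC[C@](C(=O)Oc3cc4C[C@H](c5ccc(OC)c(OC)c5OCOC)COc4c(OC)c3OC)(OC1=O)C2(C)C
F7 | step 3 | 2-(2,3-dimethoxyphenoxy)-N-methoxy-N-methylacetamide | CON(C)C(=O)COc1cccc(OC)c1OC
F8 | step 3 | 1-[3,4-dimethoxy-2-(methoxymethoxy)phenyl]-2-(2,3-dimethoxyphenoxy)ethan-1-one | O=C(COc1cccc(OC)c1OC)c1ccc(OC)c(OC)c1OCOC
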